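## Structural features

Numbering used throughout: the ring atoms are O1, O2, C3, C4 and C5, the acetic acid arm sits on C3, and the side chain on C5 runs from C6 to C17 with the phenyl ring on C17. The target 22 is a 3,3,5,5-tetrasubstituted 1,2-dioxolane in which C3 carries a methyl group and the CH2CO2H arm, and C5 carries a methyl group and a chain ending in an (E,E)-phenylbutadiene (C14=C15–C16=C17–Ph). C3 (S) and C5 (R) are fully substituted peroxy carbons separated only by the ring CH2 (C4), with the acetic acid arm and the chain on opposite faces of the ring; C7 (R) is a methyl-bearing CH one carbon away from C5, so C5/C7 form a second 1,3-pair and no two stereocentres are bonded to each other. The O–O bond rules out hydrogenation catalysts, low-valent metals, phosphines, strong hydride donors and prolonged heating; the β-peroxy ester or acid can open the ring by β-elimination under strong base; and the phenyldiene is sensitive to light, acid and any alkene reduction, so it has to be built last. The real difficulty lies in the ring: two quaternary C–O stereocentres must be made in a defined trans relationship on a ring with no neighbouring group to steer a reagent, and the remote C7 centre cannot be expected to follow from them. The feature the key step uses is that C3, C4 and C5 with their two methyl groups are the carbon skeleton of pentane-2,4-dione at the ketone oxidation level, bridged by O1–O2, and that both exocyclic bonds at the ring (C3–CH2CO2 and C5–C6) join a peroxy carbon to a CH2 that can act as a nucleophile. C6–C9 with the C7 methyl group in turn map onto 3-methylbut-2-enal, whose C7=C8 double bond is the handle for setting C7.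

## Logic of the disconnections

22 ⇒ 20. The O–H of the acid is traced back to an O–CH3 bond; no skeletal bond is cut. The acid is carried as the methyl ester because that is the oxidation level the ketene acetal delivers and because it keeps the acid proton out of the ylide and carbanion steps. The forward step must hydrolyse the ester without β-elimination of the peroxide and without touching the diene.

20 ⇒ 17 + 18. The C14=C15 double bond is cut. The diene is the most reduction-sensitive part and must be introduced after the last alkene reduction; cutting here leaves a saturated aldehyde and a three-carbon styryl phosphonate. The forward step must be E-selective and must use a base too weak to enolise the β-peroxy ester.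

17 ⇒ 16 ⇒ 15. No skeletal bond is cut; the C14 carbonyl is traced back to C14–OH and then to C14–O–Si. C14 travels as a silyl ether through the ylide chemistry and the alkene reduction, which removes any chemoselectivity question there. The demand is an acid-mild desilylation and a non-reducing, metal-free oxidation that stops at the aldehyde.

15 ⇒ 14 ⇒ 10 + 12. Unsaturation is added at C9–C10 and the C9=C10 bond is then cut. C9 is the carbonyl carbon left by the C7-setting step, so an ylide olefination attaches the whole C10–C14 unit in one operation and its geometry is irrelevant. The demand falls on the saturation step, which must reduce a C=C bond and leave the O–O bond intact; that excludes catalytic hydrogenation and calls for diimide.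

12 ⇒ 11. The P–C10 bond is cut, giving a primary bromide and a phosphine. This is a plain alkylation; the only demand is that no free phosphine is carried forward to the peroxide.

10 ⇒ 9. The C7–H bond is cut by adding C7=C8 unsaturation. This turns the C7 problem into a face-selective hydride addition to a conjugated aldehyde, which a chiral amine catalyst can control independently of the ring; 9 then has only the two ring stereocentres. The demand is reagent control strong enough to ignore the distant ring, and a separation of the two diastereomers that arise because the ring is racemic; half of the material is given up at this point.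

9 ⇒ 4 + 7 + 6. The C3–CH2(CO2CH3) bond and the C5–C6 bond are cut, both at ring peroxy carbons. Each is a bond from a cation-stabilising carbon to a nucleophilic CH2, so the ring can be bought as a symmetrical seven-carbon bis-ketal and all three partners lie one or two steps from commodity chemicals. The forward step must ionise the two equivalent ketal carbons one at a time, bring in the ester nucleophile first (the ester survives the second stage, whereas an aldehyde would not survive a ketene acetal), direct the dienol silane to react through its terminal carbon, and place the chain trans to the ester arm.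

4 ⇒ 3 ⇒ 1 + 2. The two C–OCH3 bonds are traced back to C–OH, and then the C3–O2 and C5–O1 bonds are cut. The ring is simply the 1,3-diketone with one molecule of peroxide added across both carbonyl groups. The demand is strict one-to-one stoichiometry and careful handling, because 3 and 4 are small peroxides with a high active-oxygen content.

6 ⇒ 5. The O–Si bond is cut. γ-Deprotonation with O-silylation of the enal gives the dienol silane in one step; its geometry is of no consequence.

## Other disconnections considered

Alternative 1: The future C3 and C8 are tied together as a ring C=C bond that is cleaved oxidatively later, so that C3–C8 and all three methyl groups come from mesitylene A1 through Birch reduction to the prochiral diene A2. The forward key step is a Shi-type epoxidation of A2 by the dioxirane made from a fructose-derived chiral ketone (whichever antipode gives A3 as drawn) and KHSO5. It should oxidise one of the two enantiotopic trisubstituted alkenes on the face away from the ring methyl group and give the mono-epoxide A3, forming the C5–O and C6–O bonds.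
- In its favour: the starting material is cheap, the C5/C7 relationship is set on a ring, and a catalyst fixes relative and absolute configuration in one step from an achiral compound.
- Where it is better than the chosen plan: absolute stereocontrol (the chosen plan makes the ring as a racemate and discards half the material after step 5) and precedent for the key step (dioxirane epoxidation of trisubstituted alkenes is an established class; step 4 is not).
- Against it: the oxygen placed on C5 is an epoxide oxygen, not a peroxide. The peroxide would have to come from opening the epoxide at the tertiary carbon with H2O2, with inversion to be matched to the epoxide face. That leaves a hydroxyl on C6 to be removed in the presence of an O–O bond, under conditions of the kind that normally cleave peroxides.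
- Also against it: the skipped diene is prone to rearomatisation and double epoxidation, and C3 still has to be set at the end by a peroxycarbenium substitution.
- Step economy: clearly worse; the sequence is estimated to be well over half as long again as the chosen one.

Alternative 2: The C3–C4 and O1–C5 bonds are cut, so the ring is assembled from the silylperoxy ketal A4 (C3 with its methyl group and a silyloxyethyl arm) and the 1,1-disubstituted alkene A5 (C4–C15 with C7 already set). In the forward step SnCl4 ionises A4, the CH2 terminus of A5 attacks the peroxycarbenium ion, and the silylated peroxy oxygen captures the tertiary cation at C5 to give A6.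
- In its favour: it is convergent and makes the ring, both quaternary centres and two ring bonds in one step.
- Where it is better: it belongs to a known reaction class, so on precedent it beats step 4, and C7 arrives in enantiopure form in A5 with no late asymmetric reduction.
- Where it is equal: neither plan controls the absolute configuration of the ring, and both must separate ring diastereomers against C7.
- Against it: both new centres carry a methyl group and a primary alkyl group, so there is little to bias the ring closure toward trans, whereas in step 4 the ester arm can shield one face of the C5 cation. The arm must later be taken from silyloxyethyl to acetic acid (deprotection and two oxidations) before the diene goes in. A5 needs its own enantioselective synthesis, and its monosubstituted alkene is a weaker but competing nucleophile.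
- Step economy: comparable at best once the route to A5 is counted.

Alternative 3: The O1–C5 and O2–C3 bonds are cut, so hydrogen peroxide is added across the (E)-enone A7. In the forward step 9-amino-9-deoxy-epi-quinine trifluoroacetate forms an iminium ion, H2O2 adds to C5, and the hydroperoxide closes onto the C3 carbonyl to give the 3-hydroxy-1,2-dioxolane A8.
- Where it is better: it is the only plan of the four in which a catalyst sets the absolute configuration of a ring carbon, so in principle no material is discarded.
- Where it is equal: the later C3 substitution (ketalisation, then 7 and TiCl4) is the precedented single substitution and should be trans-selective, and the finishing sequence (diene installation, hydrolysis) is the same length.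
- Against it: the β-carbon of A7 is fully substituted. Iminium formation from the hindered ketone is slow, the hydroperoxide must create a tetrasubstituted C–O centre, and the catalyst has to tell CH3 from CH2R at that carbon. Collapse to the epoxide competes, and the C7 centre may be matched or mismatched with the catalyst.
- Step economy: A7 needs a multistep synthesis with control of alkene geometry, so the total is expected to be longer than the chosen route.

Key step: step 4

Remarks on the chemistry (assumptions):
- Compound 11 is treated as a catalogue reagent; if it is not in stock it is one step from 5-bromopentan-1-ol (t-BuMe2SiCl, imidazole).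
- The sense of induction in step 5 is assigned from the usual iminium model and is to be confirmed by correlation on the first run; both enantiomers of the catalyst salt are sold.
- Compound 9 is a racemate; the enantiomer drawn is the one that leads to 22.
- Compounds 3 and 4 have a high peroxide-oxygen content and are handled on gram scale or below, behind a shield, cold and in solution, without metal tools, distillation or evaporation to dryness. All later peroxides are kept away from phosphines, hydrogenation catalysts, iron and copper salts and strong reductants.

## Route

Step 1
Reactants: 1 pentane-2,4-dione (acetylacetone); 2 hydrogen peroxide (30% aqueous)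
Product: 3 3,5-dimethyl-1,2-dioxolane-3,5-diol (cis/trans mixture)
Conditions: 30% aq. H2O2 (1.0 equiv), 0 °C → rt; Et2O extraction, kept as a solution
Reagents that add atoms: none
Why: Nucleophilic addition of hydrogen peroxide to both carbonyl groups of the 1,3-diketone gives the cyclic bis(peroxy hemiketal), a known peroxide of this diketone. Exactly one equivalent of peroxide and no acid should keep open-chain and oligomeric hydroperoxides low.

Step 2
Reactants: 3 3,5-dimethyl-1,2-dioxolane-3,5-diol
Product: 4 3,5-dimethoxy-3,5-dimethyl-1,2-dioxolane (cis/trans mixture)
Conditions: MeOH, p-toluenesulfonic acid monohydrate (cat.), 3 Å molecular sieves, 0 °C → rt; NaHCO3; stored as a titrated CH2Cl2 solution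
Reagents that add atoms: methanol, CO
Why: Acid-catalysed ketal exchange of the two hemiketal hydroxyls through ring peroxycarbenium ions, the usual way of turning 3-hydroxy- into 3-alkoxy-1,2-dioxolanes; excess methanol and the sieves drive the equilibrium. Both diastereomers are acceptable because both centres are ionised in step 4.

Step 3
Reactants: 5 3-methylbut-2-enal
Product: 6 trimethyl{[(1E)-3-methylbuta-1,3-dien-1-yl]oxy}silane
Conditions: Me3SiCl, Et3N, ZnCl2 (cat.), toluene, 60 °C; filtration, distillation under reduced pressure
Reagents that add atoms: chlorotrimethylsilane, C[Si](C)(C)Cl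
Why: Silyl dienol ether formation by O-silylation and γ-deprotonation of the enal with triethylamine gives the 1-silyloxy diene, mainly E. The geometry has no bearing on step 4.

Step 4
Reactants: 4 3,5-dimethoxy-3,5-dimethyl-1,2-dioxolane; 7 tert-butyl[(1-methoxyethenyl)oxy]dimethylsilane; 6 trimethyl{[(1E)-3-methylbuta-1,3-dien-1-yl]oxy}silane
Product: 9 methyl 2-[(3S*,5R*)-3,5-dimethyl-5-[(2E)-2-methyl-4-oxobut-2-en-1-yl]-1,2-dioxolan-3-yl]acetate (racemic trans isomer; the 3S,5R enantiomer is drawn), via mono-substituted methoxy ketal ester 8 (not isolated)
Conditions: TiCl4 (1.0 equiv), CH2Cl2, −78 °C, then 7 (1.0 equiv); TiCl4 (1.1 equiv), then 6 (1.3 equiv), −78 °C; aq. NaHCO3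
Reagents that add atoms: none
Why: Proposed new method: TiCl4 removes one methoxy group of 4 to give a ring peroxycarbenium ion, a tertiary cation stabilised by the lone pair of the adjacent peroxide oxygen, and because a second ionisation of an already cationic ring is disfavoured, one equivalent of TiCl4 followed by one equivalent of 7 should stop at 8 while the titanium is left as the much weaker Lewis acid TiCl3(OMe). A second charge of TiCl4 then ionises the remaining ketal carbon of 8 and the dienol silane 6 attacks through its terminal CH2 (vinylogous Mukaiyama mode), forming C5–C6 and releasing the conjugated aldehyde on loss of Me3SiCl. The closest known reaction type is the Lewis-acid substitution of one 3-alkoxy-1,2-dioxolane by a silyl ketene acetal or silyl enol ether; what is new is two successive ionisations on one ring and a dienol silane as the second nucleophile. No ring is closed, the dioxolane being carried through intact. C3 is created first from a planar cation and in racemic form; C5 is created second, also from a planar cation, and its configuration relative to C3 is controlled by the C3 substituents: the nucleophile should enter anti to the CH2CO2CH3 arm, which is larger than methyl and whose carbonyl oxygen can bridge the cationic carbon on its own face, so the trans isomer is expected to predominate. Absolute configuration is not controlled, so 9 is a racemate. The step needs mono- before bis-substitution (secured by the staged stoichiometry at −78 °C and by the ester of 8 being inert to the second stage, whereas an enal installed first would not survive 7), γ- rather than α-attack of 6 (secured by the steric demand of the tertiary cation), and survival of the O–O bond (favoured by low temperature and short contact with the Lewis acid).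

Step 5
Reactants: 9 methyl 2-[(3S*,5R*)-3,5-dimethyl-5-[(2E)-2-methyl-4-oxobut-2-en-1-yl]-1,2-dioxolan-3-yl]acetate (racemate)
Product: 10 methyl 2-[(3S,5R)-3,5-dimethyl-5-[(2S)-2-methyl-4-oxobutyl]-1,2-dioxolan-3-yl]acetate
Conditions: (S)-2-tert-butyl-3-methylimidazolidin-4-one trifluoroacetate (20 mol%), diethyl 2,6-dimethyl-1,4-dihydropyridine-3,5-dicarboxylate (1.2 equiv), CHCl3, −30 °C; chromatographic separation of diastereomers
Reagents that add atoms: none
Why: Iminium-ion transfer hydrogenation: the imidazolidinone condenses with the enal and the Hantzsch ester delivers hydride to C7 on the iminium face remote from the tert-butyl group, with the large CH2-dioxolanyl group trans to the iminium carbon; E and Z iminium ions interconvert faster than they are reduced, so the geometry of 9 does not matter. Each enantiomer of 9 should be reduced with the same catalyst-imposed sense at C7, giving 10 and its (3R,5S) ring diastereomer, which are separated on silica or by preparative HPLC. The descriptor at C7 is S here only because CH2CHO outranks the ring-bearing CH2; the spatial arrangement is that of C7 (R) in 22.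

Step 6
Reactants: 11 (5-bromopentyloxy)(tert-butyl)dimethylsilane
Product: 12 {5-[(tert-butyldimethylsilyl)oxy]pentyl}triphenylphosphonium bromide
Conditions: PPh3, MeCN, 80 °C; trituration with Et2O
Reagents that add atoms: triphenylphosphine, c1ccc(cc1)P(c1ccccc1)c1ccccc1
Why: SN2 quaternisation of triphenylphosphine by the primary bromide. The salt is triturated free of phosphine so that no free phosphine, which could deoxygenate the peroxide, enters step 7.

Step 7
Reactants: 10 methyl 2-[(3S,5R)-3,5-dimethyl-5-[(2S)-2-methyl-4-oxobutyl]-1,2-dioxolan-3-yl]acetate; 12 {5-[(tert-butyldimethylsilyl)oxy]pentyl}triphenylphosphonium bromide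
Product: 14 methyl 2-[(3S,5R)-5-[(2R,4Z)-9-[(tert-butyldimethylsilyl)oxy]-2-methylnon-4-en-1-yl]-3,5-dimethyl-1,2-dioxolan-3-yl]acetate, via phosphorus ylide 13 (not isolated)
Conditions: NaN(SiMe3)2 (slightly less than 1 equiv relative to 12), THF, 0 °C; then 10, −78 → −20 °C
Reagents that add atoms: none
Why: Wittig olefination with a non-stabilised ylide, preformed with a slight deficit of base so that no free amide meets the β-peroxy ester; the aldehyde reacts far faster than the ester at −78 °C. The Z geometry that should predominate is irrelevant because the alkene is saturated next.

Step 8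
Reactants: 14 methyl 2-[(3S,5R)-5-[(2R,4Z)-9-[(tert-butyldimethylsilyl)oxy]-2-methylnon-4-en-1-yl]-3,5-dimethyl-1,2-dioxolan-3-yl]acetate
Product: 15 methyl 2-[(3S,5R)-5-[(2R)-9-[(tert-butyldimethylsilyl)oxy]-2-methylnonyl]-3,5-dimethyl-1,2-dioxolan-3-yl]acetate
Conditions: KO2CN=NCO2K (excess, in portions), AcOH, MeOH/CH2Cl2, 0 °C → rt
Reagents that add atoms: none
Why: Diimide reduction: diimide, released by protonation and decarboxylation of the azodicarboxylate, transfers two hydrogens to the unhindered 1,2-disubstituted alkene in a concerted syn fashion and is known to leave O–O bonds, esters and silyl ethers alone. Catalytic hydrogenation is excluded by the peroxide.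

Step 9
Reactants: 15 methyl 2-[(3S,5R)-5-[(2R)-9-[(tert-butyldimethylsilyl)oxy]-2-methylnonyl]-3,5-dimethyl-1,2-dioxolan-3-yl]acetate
Product: 16 methyl 2-[(3S,5R)-5-[(2R)-9-hydroxy-2-methylnonyl]-3,5-dimethyl-1,2-dioxolan-3-yl]acetate
Conditions: camphor-10-sulfonic acid (10 mol%), MeOH, 0 °C → rt; NaHCO3
Reagents that add atoms: none
Why: Acid-catalysed methanolysis of a primary tert-butyldimethylsilyl ether. The methyl ester is degenerate toward methanol and the fully substituted dialkyl peroxide is stable to dilute acid.

Step 10
Reactants: 16 methyl 2-[(3S,5R)-5-[(2R)-9-hydroxy-2-methylnonyl]-3,5-dimethyl-1,2-dioxolan-3-yl]acetate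
Product: 17 methyl 2-[(3S,5R)-3,5-dimethyl-5-[(2R)-2-methyl-9-oxononyl]-1,2-dioxolan-3-yl]acetate
Conditions: Dess–Martin periodinane, NaHCO3, CH2Cl2, 0 °C → rt; filtration through silica
Reagents that add atoms: none
Why: Dess–Martin oxidation of the primary alcohol by ligand exchange at iodine followed by α-hydrogen removal. The buffered, metal-free, non-reducing conditions suit the peroxide and stop at the aldehyde.

Step 11
Reactants: 17 methyl 2-[(3S,5R)-3,5-dimethyl-5-[(2R)-2-methyl-9-oxononyl]-1,2-dioxolan-3-yl]acetate; 18 diethyl [(2E)-3-phenylprop-2-en-1-yl]phosphonate
Product: 20 methyl 2-[(3S,5R)-3,5-dimethyl-5-[(2R,9E,11E)-2-methyl-12-phenyldodeca-9,11-dien-1-yl]-1,2-dioxolan-3-yl]acetate, via sodium phosphonate carbanion 19 (not isolated)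
Conditions: NaN(SiMe3)2 (slight deficit relative to 18), THF, −78 °C; then 17, −78 °C → rt, dark
Reagents that add atoms: none
Why: Horner–Wadsworth–Emmons olefination with the allyl-stabilised phosphonate carbanion, which reacts at its α-carbon and should form C14=C15 mainly E while C16=C17 keeps its E geometry. The carbanion is too weak a base to enolise the ester at low temperature.

Step 12
Reactants: 20 methyl 2-[(3S,5R)-3,5-dimethyl-5-[(2R,9E,11E)-2-methyl-12-phenyldodeca-9,11-dien-1-yl]-1,2-dioxolan-3-yl]acetate
Product: 22 2-[(3S,5R)-3,5-dimethyl-5-[(2R,9E,11E)-2-methyl-12-phenyldodeca-9,11-dien-1-yl]-1,2-dioxolan-3-yl]acetic acid (CNP0196394.4), via the lithium carboxylate 21 (not isolated)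
Conditions: LiOH·H2O, THF/MeOH/H2O, 0 °C; then 1 M HCl to pH 3, 0 °C, dark
Reagents that add atoms: lithium hydroxide, [Li+].[OH-]
Why: Saponification of the methyl ester by acyl substitution with hydroxide, then cold acidification. Dilute hydroxide at 0 °C should be too weak a base to trigger β-elimination of the ring peroxide, and no stereocentre is epimerisable.

## Compound list

1 | pentane-2,4-dione (acetylacetone) | CC(=O)CC(C)=O | starting material
2 | hydrogen peroxide (30% aqueous) | OO | starting material
3 | 3,5-dimethyl-1,2-dioxolane-3,5-diol (cis/trans mixture) | CC1(O)CC(C)(O)OO1 | intermediate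
4 | 3,5-dimethoxy-3,5-dimethyl-1,2-dioxolane (cis/trans mixture) | COC1(C)CC(C)(OC)OO1 | intermediate
5 | 3-methylbut-2-enal | CC(C)=CC=O | starting material
6 | trimethyl{[(1E)-3-methylbuta-1,3-dien-1-yl]oxy}silane | C=C(C)/C=C/O[Si](C)(C)C | intermediate
7 | tert-butyl[(1-methoxyethenyl)oxy]dimethylsilane | C=C(OC)O[Si](C)(C)C(C)(C)C | starting material
8 | methyl 2-(5-methoxy-3,5-dimethyl-1,2-dioxolan-3-yl)acetate (racemic, both diastereomers; formed in the flask, not isolated) | COC(=O)CC1(C)CC(C)(OC)OO1 | intermediate
9 | methyl 2-[(3S*,5R*)-3,5-dimethyl-5-[(2E)-2-methyl-4-oxobut-2-en-1-yl]-1,2-dioxolan-3-yl]acetate (racemic trans isomer; 3S,5R enantiomer drawn) | O=C/C=C(\C)C[C@]1(C)C[C@@](C)(CC(=O)OC)OO1 | intermediate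
10 | methyl 2-[(3S,5R)-3,5-dimethyl-5-[(2S)-2-methyl-4-oxobutyl]-1,2-dioxolan-3-yl]acetate | O=CC[C@@H](C)C[C@]1(C)C[C@@](C)(CC(=O)OC)OO1 | intermediate
11 | (5-bromopentyloxy)(tert-butyl)dimethylsilane | BrCCCCCO[Si](C)(C)C(C)(C)C | starting material
12 | {5-[(tert-butyldimethylsilyl)oxy]pentyl}triphenylphosphonium bromide | [Br-].CC(C)(C)[Si](C)(C)OCCCCC[P+](c1ccccc1)(c1ccccc1)c1ccccc1 | intermediate
13 | {5-[(tert-butyldimethylsilyl)oxy]pentylidene}triphenylphosphorane (formed in the flask, not isolated) | CC(C)(C)[Si](C)(C)OCCCCC=P(c1ccccc1)(c1ccccc1)c1ccccc1 | intermediate
14 | methyl 2-[(3S,5R)-5-[(2R,4Z)-9-[(tert-butyldimethylsilyl)oxy]-2-methylnon-4-en-1-yl]-3,5-dimethyl-1,2-dioxolan-3-yl]acetate | CC(C)(C)[Si](C)(C)OCCCC/C=C\C[C@@H](C)C[C@]1(C)C[C@@](C)(CC(=O)OC)OO1 | intermediate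
15 | methyl 2-[(3S,5R)-5-[(2R)-9-[(tert-butyldimethylsilyl)oxy]-2-methylnonyl]-3,5-dimethyl-1,2-dioxolan-3-yl]acetate | CC(C)(C)[Si](C)(C)OCCCCCCC[C@@H](C)C[C@]1(C)C[C@@](C)(CC(=O)OC)OO1 | intermediate
16 | methyl 2-[(3S,5R)-5-[(2R)-9-hydroxy-2-methylnonyl]-3,5-dimethyl-1,2-dioxolan-3-yl]acetate | OCCCCCCC[C@@H](C)C[C@]1(C)C[C@@](C)(CC(=O)OC)OO1 | intermediate
17 | methyl 2-[(3S,5R)-3,5-dimethyl-5-[(2R)-2-methyl-9-oxononyl]-1,2-dioxolan-3-yl]acetate | O=CCCCCCC[C@@H](C)C[C@]1(C)C[C@@](C)(CC(=O)OC)OO1 | intermediate
18 | diethyl [(2E)-3-phenylprop-2-en-1-yl]phosphonate | CCOP(=O)(C/C=C/c1ccccc1)OCC | starting material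
19 | sodium (2E)-1-(diethoxyphosphoryl)-3-phenylprop-2-en-1-ide (formed in the flask, not isolated) | CCOP(=O)(OCC)[CH-]/C=C/c1ccccc1.[Na+] | intermediate
20 | methyl 2-[(3S,5R)-3,5-dimethyl-5-[(2R,9E,11E)-2-methyl-12-phenyldodeca-9,11-dien-1-yl]-1,2-dioxolan-3-yl]acetate | C[C@H](CCCCCC/C=C/C=C/c1ccccc1)C[C@]1(C)C[C@@](C)(CC(=O)OC)OO1 | intermediate
21 | lithium 2-[(3S,5R)-3,5-dimethyl-5-[(2R,9E,11E)-2-methyl-12-phenyldodeca-9,11-dien-1-yl]-1,2-dioxolan-3-yl]acetate (formed in the flask, not isolated) | C[C@H](CCCCCC/C=C/C=C/c1ccccc1)C[C@]1(C)C[C@@](C)(CC(=O)[O-])OO1.[Li+] | intermediate
22 | 2-[(3S,5R)-3,5-dimethyl-5-[(2R,9E,11E)-2-methyl-12-phenyldodeca-9,11-dien-1-yl]-1,2-dioxolan-3-yl]acetic acid | C[C@H](CCCCCC/C=C/C=C/c1ccccc1)C[C@]1(C)C[C@@](C)(CC(=O)O)OO1 | target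

## Step count and least certain steps

Total step count: 12. Longest linear sequence: 10 steps (steps 1, 2, 4, 5, 7, 8, 9, 10, 11, 12).

**Step 4 (key step).** Several processes can fail.
- Loss of staging (double substitution by 7, or none), because the two ketal carbons are equivalent and the plan rests on the second ionisation being slow.
- Lewis-acid-induced heterolysis of the O–O bond, or proton loss from C4 of the cation.
- Attack of 6 through its α-carbon, or its oligomerisation by TiCl4.
- Low facial preference at C5, because CH3 and CH2CO2CH3 differ only moderately in size.

Fallback, from 4 and 7, returning at 9: the two substitutions are run as separate operations of the precedented single-substitution type, followed by a metathesis.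
- Compound 4 in excess is treated with TiCl4 and 7 at −78 °C, and 8 is isolated by chromatography with recovery of 4.
- Compound 8 is treated with SnCl4 and trimethyl(2-methylallyl)silane, an allylsilane being the best-established carbon nucleophile for 3-alkoxy-1,2-dioxolanes, to give methyl 2-[(3S*,5R*)-3,5-dimethyl-5-(2-methylprop-2-en-1-yl)-1,2-dioxolan-3-yl]acetate F1.
- Cross-metathesis of F1 with (E)-but-2-enal gives 9. The catalyst is the second-generation Hoveyda–Grubbs catalyst, [1,3-bis(2,4,6-trimethylphenyl)imidazolidin-2-ylidene]dichloro(2-isopropoxybenzylidene)ruthenium, in CH2Cl2 at 40 °C; formation of β,β-disubstituted enals from 1,1-disubstituted alkenes is a known use of this reaction.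

If the ring itself does not survive ionisation, this fallback fails too, and the annulation of Alternative 2 would be the remaining option.

**Step 5.** The likely failures are insufficient discrimination between the two β-substituents at C7 (methyl against CH2-ring) and co-elution of the two diastereomers, whose stereocentres are remote from each other. Fallback, from 9, returning at 10:
- Racemic 9 is first resolved by preparative chromatography on a chiral stationary phase (amylose tris(3,5-dimethylphenylcarbamate)).
- The (3S,5R) enantiomer is then reduced with an ene-reductase of the Old Yellow Enzyme family (NADPH recycled by glucose and glucose dehydrogenase, pH 7 buffer, 25 °C), a known biocatalytic reduction of β-methyl enals, with the enzyme screened for the required sense.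

This removes the diastereomer separation and replaces the small-molecule catalyst; it makes no compound outside the list (F0).

**Step 2.** The likely failures are ring opening to the β-hydroperoxy ketone with loss of hydrogen peroxide under acid, and incomplete exchange giving hydroxy/methoxy mixtures. Fallback, from 3, returning at 9:
- Compound 3 is silylated under neutral, irreversible conditions (Me3SiCl, imidazole, CH2Cl2, 0 °C) to 3,5-dimethyl-3,5-bis(trimethylsilyloxy)-1,2-dioxolane F2.
- F2 replaces 4 in step 4: the silyloxy groups are ionised by TiCl4 in the same staged way, with methyl 2-[3,5-dimethyl-5-(trimethylsilyloxy)-1,2-dioxolan-3-yl]acetate F3 taking the place of 8.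

**Step 11.** The likely failures are incomplete E-selectivity at C14=C15 and arrest at the β-oxido phosphonate stage, which would require warmer, more basic conditions that endanger the β-peroxy ester. Fallback, from 17, returning at 20:
- Wittig reaction of 17 with the stabilised ylide (triphenylphosphoranylidene)acetaldehyde (CH2Cl2, 40 °C, no added base) gives methyl 2-[(3S,5R)-3,5-dimethyl-5-[(2R,9E)-2-methyl-11-oxoundec-9-en-1-yl]-1,2-dioxolan-3-yl]acetate F4.
- Horner–Wadsworth–Emmons reaction of F4 with diethyl benzylphosphonate (NaN(SiMe3)2, THF, −78 → 0 °C) gives 20.

Each double bond is then made by a reaction class with a strong intrinsic E preference.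

## Further compounds

F1 | step 4 | methyl 2-[(3S*,5R*)-3,5-dimethyl-5-(2-methylprop-2-en-1-yl)-1,2-dioxolan-3-yl]acetate (racemate; 3S,5R enantiomer drawn) | C=C(C)C[C@]1(C)C[C@@](C)(CC(=O)OC)OO1
F0 | step 5 | none | none
F2 | step 2 | 3,5-dimethyl-3,5-bis(trimethylsilyloxy)-1,2-dioxolane | C[Si](C)(C)OC1(C)CC(C)(O[Si](C)(C)C)OO1
F3 | step 2 | methyl 2-[3,5-dimethyl-5-(trimethylsilyloxy)-1,2-dioxolan-3-yl]acetate | COC(=O)CC1(C)CC(C)(O[Si](C)(C)C)OO1
F4 | step 11 | methyl 2-[(3S,5R)-3,5-dimethyl-5-[(2R,9E)-2-methyl-11-oxoundec-9-en-1-yl]-1,2-dioxolan-3-yl]acetate | O=C/C=C/CCCCCC[C@@H](C)C[C@]1(C)C[C@@](C)(CC(=O)OC)OO1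
A1 | alternative 1 | mesitylene (1,3,5-trimethylbenzene) | Cc1cc(C)cc(C)c1
A2 | alternative 1 | 1,3,5-trimethylcyclohexa-1,4-diene | CC1=CC(C)C=C(C)C1
A3 | alternative 1 | (1R,5R,6S)-1,3,5-trimethyl-7-oxabicyclo[4.1.0]hept-3-ene | C[C@@]12CC(C)=C[C@@H](C)[C@@H]1O2
A4 | alternative 2 | tert-butyl{[3-methoxy-3-(triethylsilylperoxy)butyl]oxy}diphenylsilane | COC(C)(CCO[Si](c1ccccc1)(c1ccccc1)C(C)(C)C)OO[Si](CC)(CC)CC
A5 | alternative 2 | (4R)-2,4-dimethyldodeca-1,11-diene | C=C(C)C[C@H](C)CCCCCCC=C
A6 | alternative 2 | tert-butyl{2-[(3R,5R)-3,5-dimethyl-5-[(2R)-2-methyldec-9-en-1-yl]-1,2-dioxolan-3-yl]ethoxy}diphenylsilane | C=CCCCCCC[C@@H](C)C[C@]1(C)C[C@@](C)(CCO[Si](c2ccccc2)(c2ccccc2)C(C)(C)C)OO1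
A7 | alternative 3 | (3E,6R)-4,6-dimethyltetradeca-3,13-dien-2-one | CC(=O)/C=C(\C)C[C@H](C)CCCCCCC=C
A8 | alternative 3 | (5R)-3,5-dimethyl-5-[(2R)-2-methyldec-9-en-1-yl]-1,2-dioxolan-3-ol (C3 undefined) | C=CCCCCCC[C@@H](C)C[C@]1(C)CC(C)(O)OO1
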